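Locants: five-membered ring C1 (angular methyl), C2 (angelate), C3, C4 (carbinol), C5 (ring-fusion CH); seven-membered ring C1, C5, C6 (aryl ester), C7, C8 (methyl)=C9, C10. The seven-membered ring is cut at C7–C8 and C9–C10: its C6 oxygen, the skipped relation of C5=C6 and C8=C9, and the quaternary C1 map onto a rhodium-catalysed (5+2) cycloaddition. The precursor is a bicyclo[3.1.0]hexane, cyclopropane C1–C5–C10 fused to the finished cyclopentane, whose C5 carries the silyl enol ether C6(OSiMe3)=C7H2. With 1-(trimethylsilyl)propyne, strain release opens C5–C10 and forms both C–C bonds in one operation; protonation, directed reduction and two acylations finish.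

Key step: step 8

Remark: the target is read as the (1R,3R,3aS,4S,8aR)-octahydroazulene carrying a (Z)-2-methylbut-2-enoate; in enone 1 the carbonyl carbon becomes C4, the alkene carbons C5 and C1, and the silyloxy carbon C2.

Step 1
Reactants: 1 (R)-4-[(tert-butyldimethylsilyl)oxy]cyclopent-2-en-1-one
Product: 3 (R)-4-[(tert-butyldimethylsilyl)oxy]-3-methylcyclopent-2-en-1-one, via lithium enolate 2 (not isolated)
Conditions: Me2CuLi, THF, −78 °C; then PhS(Cl)=NtBu, −78 °C to rt
Reagents that add atoms: lithium dimethylcuprate, [Li+].C[Cu-]C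
Why: Cuprate conjugate addition anti to the silyloxy group gives enolate 2, which the sulfinimidoyl chloride dehydrogenates in the same flask (α-sulfenylation then syn elimination, Mukaiyama dehydrogenation) to the β-methyl enone without touching the C2 centre.

Step 2
Reactants: 3 (R)-4-[(tert-butyldimethylsilyl)oxy]-3-methylcyclopent-2-en-1-one
Product: 4 (R)-4-[(tert-butyldimethylsilyl)oxy]-2-iodo-3-methylcyclopent-2-en-1-one
Conditions: I2, pyridine, CH2Cl2, 0 °C to rt
Reagents that add atoms: iodine, II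
Why: α-Iodination of the enone by pyridine-mediated addition, iodination and elimination (Baylis–Hillman-type α-halogenation) should place iodine on C5.

Step 3
Reactants: 4 (R)-4-[(tert-butyldimethylsilyl)oxy]-2-iodo-3-methylcyclopent-2-en-1-one
Product: 5 (R)-4-[(tert-butyldimethylsilyl)oxy]-2-(1-ethoxyethenyl)-3-methylcyclopent-2-en-1-one
Conditions: Bu3SnC(OEt)=CH2, Pd(PPh3)4 (cat.), CuI (cat.), DMF, 50 °C
Reagents that add atoms: tributyl(1-ethoxyvinyl)stannane, CCCC[Sn](CCCC)(CCCC)C(=C)OCC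
Why: Stille coupling of the α-iodoenone installs C6 and C7 as a masked acetyl group that is inert to the Grignard reagent of the next step.

Step 4
Reactants: 5 (R)-4-[(tert-butyldimethylsilyl)oxy]-2-(1-ethoxyethenyl)-3-methylcyclopent-2-en-1-one
Product: 7 1-[(3R,5R)-3,5-dihydroxy-2-methyl-5-(propan-2-yl)cyclopent-1-en-1-yl]ethan-1-one, via tertiary alcohol 6 (not isolated)
Conditions: iPrMgCl, LaCl3·2LiCl, THF, −78 to 0 °C; then 48% aq. HF, MeCN, 0 °C to rt (same flask)
Reagents that add atoms: isopropylmagnesium chloride, CC(C)[Mg]Cl; water, O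
Why: Lanthanide-promoted Grignard 1,2-addition to the C4 ketone anti to the C2 silyloxy group should set C4 with its hydroxyl cis to the C2 oxygen, and aqueous HF then hydrolyses the enol ether to the methyl ketone and cleaves the silyl ether.

Step 5
Reactants: 7 1-[(3R,5R)-3,5-dihydroxy-2-methyl-5-(propan-2-yl)cyclopent-1-en-1-yl]ethan-1-one
Product: 8 1-[(3R,5R)-2-methyl-5-(propan-2-yl)-3,5-[(1,1,3,3-tetraisopropyldisiloxane-1,3-diyl)bis(oxy)]cyclopent-1-en-1-yl]ethan-1-one
Conditions: (iPr2SiCl)2O, imidazole, DMF, rt to 50 °C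
Reagents that add atoms: 1,3-dichloro-1,1,3,3-tetraisopropyldisiloxane, CC(C)[Si](Cl)(C(C)C)O[Si](Cl)(C(C)C)C(C)C
Why: Double silylation of the cis-1,3-diol closes an eight-membered cyclic disiloxane that protects both hydroxyls, holds both oxygens axial on one face of the cyclopentene and leaves the isopropyl group equatorial.

Step 6
Reactants: 8 disiloxane-bridged enone
Product: 9 1-[(1R,2R,4R,5R)-5-methyl-2-(propan-2-yl)-2,4-[(1,1,3,3-tetraisopropyldisiloxane-1,3-diyl)bis(oxy)]bicyclo[3.1.0]hexan-1-yl]ethan-1-one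
Conditions: Me3S(O)I, NaH, DMSO, rt to 50 °C
Reagents that add atoms: trimethylsulfoxonium iodide, C[S+](C)(C)=O.[I-]
Why: Corey–Chaykovsky cyclopropanation (ylide addition to C1, 3-exo-tet closure at C5) on the face opposite the disiloxane bridge should set C1 and C5 with the new CH2 (C10) trans to both oxygens and cis to isopropyl.

Step 7
Reactants: 9 bridged cyclopropyl methyl ketone
Product: 10 (1S,2R,4R,5R)-5-methyl-2-(propan-2-yl)-2,4-[(1,1,3,3-tetraisopropyldisiloxane-1,3-diyl)bis(oxy)]-1-[1-(trimethylsilyloxy)ethenyl]bicyclo[3.1.0]hexane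
Conditions: Me3SiOTf, Et3N, CH2Cl2, 0 °C
Reagents that add atoms: trimethylsilyl trifluoromethanesulfonate, C[Si](C)(C)OS(=O)(=O)C(F)(F)F
Why: Soft enolisation and O-silylation of the methyl ketone, whose CH3 is the only enolisable position, gives the 2-silyloxyvinyl cyclopropane with the ring centres unchanged.

Step 8
Reactants: 10 bridged 2-silyloxyvinyl cyclopropane; 11 1-(trimethylsilyl)propyne
Product: 12 (1R,3R,8aR)-6,8a-dimethyl-3-(propan-2-yl)-1,3-[(1,1,3,3-tetraisopropyldisiloxane-1,3-diyl)bis(oxy)]-7-(trimethylsilyl)-4-(trimethylsilyloxy)-1,2,3,5,8,8a-hexahydroazulene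
Conditions: [Rh(CO)2Cl]2 (5 mol %), 11 (3 equiv), ClCH2CH2Cl, 80 °C
Reagents that add atoms: none
Why: Monovalent rhodium binds the enol-ether alkene C6=C7 and inserts into the strained, less substituted cyclopropane bond C5–C10 to give a σ-alkyl (C10) π-allyl (C5–C6–C7) rhodacycle, the alkyne inserts at the allyl terminus C7, and reductive elimination joins C9 to C10. The closest known reaction is the rhodium-catalysed intermolecular (5+2) cycloaddition of 1-substituted vinylcyclopropanes with alkynes, here applied to a ring-fused cyclopropane whose vinyl group is a silyl enol ether. The seven-membered ring closes as a two-bond (5+2) annulation, C7–C8 by migratory insertion and C9–C10 by C(sp3)–C(sp2) reductive elimination from an eight-membered rhodacycle. No new stereocentre forms: C5 becomes trigonal, and quaternary C1, set in step 6, is carried through because its bonds to C5 and C10 are never broken. The step needs cleavage of C5–C10 and not of the ring-fusion bond C5–C1, which the unsubstituted CH2 terminus secures (primary alkyl rhodium, no β-hydrogen on C1). It also needs methyl on C8, which the bulky SiMe3 group secures by staying distal to the first-formed C7–C8 bond and ending on C9.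

Step 9
Reactants: 12 bridged bis-silyl cycloheptadiene
Product: 14 (1R,3R,3aR,8aR)-6,8a-dimethyl-3-(propan-2-yl)-1,3-[(1,1,3,3-tetraisopropyldisiloxane-1,3-diyl)bis(oxy)]-2,3,3a,5,8,8a-hexahydroazulen-4(1H)-one, via silyl ketone 13 (not isolated)
Conditions: CF3CO2H, CH2Cl2, −20 to 0 °C
Reagents that add atoms: none
Why: Acid hydrolysis of the silyl enol ether should protonate C5 kinetically on the face opposite the disiloxane bridge and the angular methyl (trans ring fusion), and protodesilylation of the vinylsilane by ipso protonation at C9 through the tertiary β-silyl cation at C8 keeps the alkene at C8=C9.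

Step 10
Reactants: 14 bridged trans-fused ketone
Product: 15 (1R,3R,3aR,8aR)-1,3-dihydroxy-6,8a-dimethyl-3-(propan-2-yl)-2,3,3a,5,8,8a-hexahydroazulen-4(1H)-one
Conditions: HF·pyridine, pyridine, THF, 0 °C to rt
Reagents that add atoms: none
Why: Fluoride cleavage of the disiloxane under buffered, non-basic conditions frees the C2 and C4 hydroxyls without enolising the β,γ-unsaturated β-hydroxy ketone.

Step 11
Reactants: 15 diol ketone; 16 angelic acid, (2Z)-2-methylbut-2-enoic acid
Product: 18 (1R,3R,3aR,8aR)-3-hydroxy-6,8a-dimethyl-4-oxo-3-(propan-2-yl)-1,2,3,3a,4,5,8,8a-octahydroazulen-1-yl (2Z)-2-methylbut-2-enoate, via mixed anhydride 17 (not isolated)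
Conditions: 16, 2,4,6-Cl3C6H2COCl, Et3N, toluene, rt; then 15, 75 °C
Reagents that add atoms: none
Why: Yamaguchi esterification without DMAP should acylate the only secondary hydroxyl (C2) at the less hindered angeloyl carbonyl of 17 and keep the Z double bond of the angelate.

Step 12
Reactants: 18 angelate ketone
Product: 19 (1R,3R,3aS,4S,8aR)-3,4-dihydroxy-6,8a-dimethyl-3-(propan-2-yl)-1,2,3,3a,4,5,8,8a-octahydroazulen-1-yl (2Z)-2-methylbut-2-enoate
Conditions: Me4NBH(OAc)3, AcOH, MeCN, −20 °C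
Reagents that add atoms: none
Why: Evans–Saksena reduction, with hydride delivered intramolecularly from the acetoxyborohydride bound to the C4 hydroxyl, should set C6 as the 1,3-anti diol (C6 hydroxyl trans to the C4 hydroxyl, cis to H5) and leave the enoate untouched.

Step 13
Reactants: 19 angelate diol; 20 4-acetoxybenzoyl chloride
Product: 21 (1R,3R,3aS,4S,8aR)-4-[(4-acetoxybenzoyl)oxy]-3-hydroxy-6,8a-dimethyl-3-(propan-2-yl)-1,2,3,3a,4,5,8,8a-octahydroazulen-1-yl (2Z)-2-methylbut-2-enoate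
Conditions: pyridine, DMAP (cat.), CH2Cl2, 0 °C to rt
Reagents that add atoms: none
Why: Nucleophile-catalysed acylation of the secondary C6 hydroxyl by the acid chloride; the tertiary C4 hydroxyl does not react.

Step 14
Reactants: 21 acetoxybenzoate
Product: 22 (1R,3R,3aS,4S,8aR)-3-hydroxy-4-[(4-hydroxybenzoyl)oxy]-6,8a-dimethyl-3-(propan-2-yl)-1,2,3,3a,4,5,8,8a-octahydroazulen-1-yl (2Z)-2-methylbut-2-enoate
Conditions: pyrrolidine, CH2Cl2, 0 °C
Reagents that add atoms: none
Why: Aminolysis of the phenyl acetate, far faster than that of the alkyl benzoate or the hindered angelate, should release the phenol.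

Compound list

1 | (R)-4-[(tert-butyldimethylsilyl)oxy]cyclopent-2-en-1-one | CC(C)(C)[Si](C)(C)O[C@@H]1CC(=O)C=C1 | starting material
2 | lithium (3R,4R)-4-[(tert-butyldimethylsilyl)oxy]-3-methylcyclopent-1-en-1-olate (methyl trans to silyloxy) | CC(C)(C)[Si](C)(C)O[C@@H]1CC(O[Li])=C[C@H]1C | intermediate
3 | (R)-4-[(tert-butyldimethylsilyl)oxy]-3-methylcyclopent-2-en-1-one | CC(C)(C)[Si](C)(C)O[C@@H]1CC(=O)C=C1C | intermediate
4 | (R)-4-[(tert-butyldimethylsilyl)oxy]-2-iodo-3-methylcyclopent-2-en-1-one | CC(C)(C)[Si](C)(C)O[C@@H]1CC(=O)C(I)=C1C | intermediate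
5 | (R)-4-[(tert-butyldimethylsilyl)oxy]-2-(1-ethoxyethenyl)-3-methylcyclopent-2-en-1-one | CC(C)(C)[Si](C)(C)O[C@@H]1CC(=O)C(C(=C)OCC)=C1C | intermediate
6 | (1R,4R)-4-[(tert-butyldimethylsilyl)oxy]-2-(1-ethoxyethenyl)-3-methyl-1-(propan-2-yl)cyclopent-2-en-1-ol | CC(C)(C)[Si](C)(C)O[C@@H]1C[C@@](O)(C(C)C)C(C(=C)OCC)=C1C | intermediate
7 | 1-[(3R,5R)-3,5-dihydroxy-2-methyl-5-(propan-2-yl)cyclopent-1-en-1-yl]ethan-1-one (cis-diol) | O[C@@H]1C[C@@](O)(C(C)C)C(C(C)=O)=C1C | intermediate
8 | 1-[(3R,5R)-2-methyl-5-(propan-2-yl)-3,5-[(1,1,3,3-tetraisopropyldisiloxane-1,3-diyl)bis(oxy)]cyclopent-1-en-1-yl]ethan-1-one | CC(C)[Si]1(C(C)C)O[C@@H]2C[C@@](O[Si](C(C)C)(C(C)C)O1)(C(C)C)C(C(C)=O)=C2C | intermediate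
9 | 1-[(1R,2R,4R,5R)-5-methyl-2-(propan-2-yl)-2,4-[(1,1,3,3-tetraisopropyldisiloxane-1,3-diyl)bis(oxy)]bicyclo[3.1.0]hexan-1-yl]ethan-1-one (cyclopropane CH2 trans to both oxygens) | CC(C)[Si]1(C(C)C)O[C@@H]2C[C@@](O[Si](C(C)C)(C(C)C)O1)(C(C)C)[C@@]3(C(C)=O)C[C@@]23C | intermediate
10 | (1S,2R,4R,5R)-5-methyl-2-(propan-2-yl)-2,4-[(1,1,3,3-tetraisopropyldisiloxane-1,3-diyl)bis(oxy)]-1-[1-(trimethylsilyloxy)ethenyl]bicyclo[3.1.0]hexane (same spatial arrangement as 9) | CC(C)[Si]1(C(C)C)O[C@@H]2C[C@@](O[Si](C(C)C)(C(C)C)O1)(C(C)C)[C@@]3(C(=C)O[Si](C)(C)C)C[C@@]23C | intermediate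
11 | 1-(trimethylsilyl)propyne | C[Si](C)(C)C#CC | starting material
12 | (1R,3R,8aR)-6,8a-dimethyl-3-(propan-2-yl)-1,3-[(1,1,3,3-tetraisopropyldisiloxane-1,3-diyl)bis(oxy)]-7-(trimethylsilyl)-4-(trimethylsilyloxy)-1,2,3,5,8,8a-hexahydroazulene | CC(C)[Si]3(C(C)C)O[C@@H]1C[C@@](O[Si](C(C)C)(C(C)C)O3)(C(C)C)C2=C(O[Si](C)(C)C)CC(C)=C([Si](C)(C)C)C[C@]21C | intermediate
13 | (1R,3R,3aR,8aR)-6,8a-dimethyl-3-(propan-2-yl)-1,3-[(1,1,3,3-tetraisopropyldisiloxane-1,3-diyl)bis(oxy)]-7-(trimethylsilyl)-2,3,3a,5,8,8a-hexahydroazulen-4(1H)-one | CC(C)[Si]3(C(C)C)O[C@@H]1C[C@@](O[Si](C(C)C)(C(C)C)O3)(C(C)C)[C@@H]2C(=O)CC(C)=C([Si](C)(C)C)C[C@]21C | intermediate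
14 | (1R,3R,3aR,8aR)-6,8a-dimethyl-3-(propan-2-yl)-1,3-[(1,1,3,3-tetraisopropyldisiloxane-1,3-diyl)bis(oxy)]-2,3,3a,5,8,8a-hexahydroazulen-4(1H)-one (trans-fused) | CC(C)[Si]3(C(C)C)O[C@@H]1C[C@@](O[Si](C(C)C)(C(C)C)O3)(C(C)C)[C@@H]2C(=O)CC(C)=CC[C@]21C | intermediate
15 | (1R,3R,3aR,8aR)-1,3-dihydroxy-6,8a-dimethyl-3-(propan-2-yl)-2,3,3a,5,8,8a-hexahydroazulen-4(1H)-one | O[C@@H]1C[C@@](O)(C(C)C)[C@@H]2C(=O)CC(C)=CC[C@]21C | intermediate
16 | angelic acid, (2Z)-2-methylbut-2-enoic acid | C/C=C(/C)C(O)=O | starting material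
17 | (2Z)-2-methylbut-2-enoic 2,4,6-trichlorobenzoic anhydride | C/C=C(/C)C(=O)OC(=O)c1c(Cl)cc(Cl)cc1Cl | intermediate
18 | (1R,3R,3aR,8aR)-3-hydroxy-6,8a-dimethyl-4-oxo-3-(propan-2-yl)-1,2,3,3a,4,5,8,8a-octahydroazulen-1-yl (2Z)-2-methylbut-2-enoate | C/C=C(/C)C(=O)O[C@@H]1C[C@@](O)(C(C)C)[C@@H]2C(=O)CC(C)=CC[C@]21C | intermediate
19 | (1R,3R,3aS,4S,8aR)-3,4-dihydroxy-6,8a-dimethyl-3-(propan-2-yl)-1,2,3,3a,4,5,8,8a-octahydroazulen-1-yl (2Z)-2-methylbut-2-enoate | C/C=C(/C)C(=O)O[C@@H]1C[C@@](O)(C(C)C)[C@@H]2[C@@H](O)CC(C)=CC[C@]21C | intermediate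
20 | 4-acetoxybenzoyl chloride | CC(=O)Oc1ccc(cc1)C(Cl)=O | starting material
21 | (1R,3R,3aS,4S,8aR)-4-[(4-acetoxybenzoyl)oxy]-3-hydroxy-6,8a-dimethyl-3-(propan-2-yl)-1,2,3,3a,4,5,8,8a-octahydroazulen-1-yl (2Z)-2-methylbut-2-enoate | C/C=C(/C)C(=O)O[C@@H]1C[C@@](O)(C(C)C)[C@@H]2[C@@H](OC(=O)c3ccc(OC(C)=O)cc3)CC(C)=CC[C@]21C | intermediate
22 | (1R,3R,3aS,4S,8aR)-3-hydroxy-4-[(4-hydroxybenzoyl)oxy]-6,8a-dimethyl-3-(propan-2-yl)-1,2,3,3a,4,5,8,8a-octahydroazulen-1-yl (2Z)-2-methylbut-2-enoate | C/C=C(/C)C(=O)O[C@@H]1C[C@@](O)(C(C)C)[C@@H]2[C@@H](OC(=O)c3ccc(O)cc3)CC(C)=CC[C@]21C | target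

Total step count: 14. Longest linear sequence: 14 steps (from 1; compounds 11, 16 and 20 are purchased).

Steps most likely to fail

Step 8. The crowded, fully substituted cyclopropane may undergo rhodium insertion so slowly that alkyne oligomerisation takes over, or regiocontrol may be lost in the alkyne insertion. The fallback sets out from 9 and comes back at 14 by a stepwise ring opening and ring-closing metathesis. Homoconjugate addition of (CH2=CH)2CuLi with BF3·OEt2 at the cyclopropane CH2 (C10) of 9 should cleave C5–C10, and protonation of the enolate on the unbridged face should give the allyl ketone F1. Palladium-catalysed α-alkenylation of its methyl ketone with 2-bromopropene (Pd(OAc)2, P(tBu)3, LiN(SiMe3)2) should give the diene ketone F2. Ring-closing metathesis with the second-generation Grubbs catalyst then closes C8=C9 and should deliver 14.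

Step 6. The ylide may fail to add in conjugate fashion to the twisted, tetrasubstituted enone, or may attack the carbonyl group instead. The fallback sets out from 8 and comes back at 9 by a hydroxyl-directed carbenoid route. Reduction of 8 with NaBH4 and CeCl3·7H2O should give the allylic alcohol F3 (either C6 epimer serves). Simmons–Smith cyclopropanation with Et2Zn and CH2I2, directed by the C6 hydroxyl onto the only open face, should give the cyclopropyl carbinol F4. Dess–Martin oxidation returns 9.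

Step 9. The acid may move the C8=C9 double bond into conjugation with the new C6 ketone, or may erode the disiloxane before C5 is protonated. The fallback sets out from 12 and comes back at 14 without strong acid. Citric acid in methanol at 0 °C should cleave only the silyl enol ether and give the silyl ketone 13, now isolated. Ipso-iododesilylation with N-iodosuccinimide in MeCN should give the vinyl iodide F5 with the alkene held in place. Reduction of the C–I bond with Bu3SnH and Pd(PPh3)4 should give 14.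

Further compounds

F1 | step 8 | 1-[2-methyl-2-(prop-2-en-1-yl)cyclopentyl]ethan-1-one carrying the isopropyl group and disiloxane bridge of 14, acetyl trans to allyl | CC(C)[Si]3(C(C)C)O[C@@H]1C[C@@](O[Si](C(C)C)(C(C)C)O3)(C(C)C)[C@H](C(C)=O)[C@@]1(C)CC=C
F2 | step 8 | 3-methylbut-3-en-1-one analogue of F1 (side chain C(=O)CH2C(CH3)=CH2 on C5) | CC(C)[Si]3(C(C)C)O[C@@H]1C[C@@](O[Si](C(C)C)(C(C)C)O3)(C(C)C)[C@H](C(=O)CC(C)=C)[C@@]1(C)CC=C
F3 | step 6 | allylic alcohol from 8, 1-hydroxyethyl in place of acetyl, C6 configuration not controlled | CC(C)[Si]1(C(C)C)O[C@@H]2C[C@@](O[Si](C(C)C)(C(C)C)O1)(C(C)C)C(C(C)O)=C2C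
F4 | step 6 | cyclopropyl carbinol, 1-hydroxyethyl analogue of 9, C6 configuration not controlled | CC(C)[Si]1(C(C)C)O[C@@H]2C[C@@](O[Si](C(C)C)(C(C)C)O1)(C(C)C)[C@@]3(C(C)O)C[C@@]23C
F5 | step 9 | 7-iodo analogue of 14 (iodine on C9) | CC(C)[Si]3(C(C)C)O[C@@H]1C[C@@](O[Si](C(C)C)(C(C)C)O3)(C(C)C)[C@@H]2C(=O)CC(C)=C(I)C[C@]21C
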